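The target is cut at the bond between the benzylic CH2 on lactone C-3 and the carbon of ring B (the arene carrying the open diol arm) that lies para to its phenolic oxygen. Because this CH2 sits β to the lactone carbonyl, it is the electrophilic terminus of an α-methylene-γ-butyrolactone: a rhodium-catalysed 1,4-addition of the ring-B arylboronate, protonation and base equilibration join the two halves and set the trans C-3/C-4 relationship. Both halves come from one anti-aldol-derived aryl bromide: acid closes it to the (2R,3S)-dihydrobenzofuran of the lactone half (lactone C-4 from (S)-epichlorohydrin), and borylation gives the (1S,2S)-diol half.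

Key step: step 13

Remark: ring A is the guaiacyl ring of the diol arm, ring B the arene bearing the diol arm and the C-3 benzyl CH2, ring C the arene of the dihydrobenzofuran, ring D the guaiacyl ring at dihydrobenzofuran C-2.

Assumption: in step 5 the (S)-auxiliary is taken to give the (2R,3S)-anti adduct (attack on the chelated Z-enolate anti to the 4-benzyl group); should the sense prove opposite, the (R)-auxiliary is used and nothing else changes.

Step 1
Reactants: 1 5-bromo-2-hydroxy-3-methoxybenzaldehyde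
Product: 2 5-bromo-3-methoxy-2-[(4-methoxybenzyl)oxy]benzaldehyde
Conditions: PMBCl, K2CO3, KI (cat.), DMF, 60 °C
Reagents that add atoms: 4-methoxybenzyl chloride (PMBCl), COc1ccc(CCl)cc1
Why: Williamson etherification of the phenoxide; the PMB ether is chosen because it is later acid-labile for the ring closure and hydrogenolysable in the final deprotection.

Step 2
Reactants: 2 5-bromo-3-methoxy-2-[(4-methoxybenzyl)oxy]benzaldehyde
Product: 3 {5-bromo-3-methoxy-2-[(4-methoxybenzyl)oxy]phenyl}acetonitrile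
Conditions: TosMIC, KOtBu, DME, −40 °C to rt; then MeOH, reflux
Reagents that add atoms: p-toluenesulfonylmethyl isocyanide (TosMIC), Cc1ccc(cc1)S(=O)(=O)C[N+]#[C-]
Why: van Leusen reductive cyanation: the TosMIC anion adds to the aldehyde, the oxazoline opens, and methanolysis expels formate and sulfinate to give the one-carbon-homologated nitrile.

Step 3
Reactants: 3 {5-bromo-3-methoxy-2-[(4-methoxybenzyl)oxy]phenyl}acetonitrile
Product: 4 {5-bromo-3-methoxy-2-[(4-methoxybenzyl)oxy]phenyl}acetic acid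
Conditions: KOH, EtOH/H2O, reflux; then cold 1 M HCl to pH 3
Reagents that add atoms: water (as hydroxide), O
Why: Basic nitrile hydrolysis to the carboxylate; the aryl bromide and the PMB ether are inert to hydroxide and to the brief mild acidification.

Step 4
Reactants: 4 {5-bromo-3-methoxy-2-[(4-methoxybenzyl)oxy]phenyl}acetic acid; 5 (S)-4-benzyl-1,3-oxazolidin-2-one
Product: 6 (S)-4-benzyl-3-({5-bromo-3-methoxy-2-[(4-methoxybenzyl)oxy]phenyl}acetyl)-1,3-oxazolidin-2-one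
Conditions: PivCl, Et3N, THF, −20 °C; then 5, LiCl, −20 °C to rt
Reagents that add atoms: none
Why: N-acylation of the oxazolidinone through the mixed pivalic anhydride (LiCl-assisted), a standard attachment of the auxiliary.

Step 5
Reactants: 6 (S)-4-benzyl-3-({5-bromo-3-methoxy-2-[(4-methoxybenzyl)oxy]phenyl}acetyl)-1,3-oxazolidin-2-one; 7 4-(benzyloxy)-3-methoxybenzaldehyde
Product: 8 (4S)-4-benzyl-3-[(2R,3S)-3-[4-(benzyloxy)-3-methoxyphenyl]-2-{5-bromo-3-methoxy-2-[(4-methoxybenzyl)oxy]phenyl}-3-(trimethylsilyloxy)propanoyl]-1,3-oxazolidin-2-one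
Conditions: MgCl2 (0.2 equiv), Et3N, TMSCl, EtOAc, 23 °C
Reagents that add atoms: chlorotrimethylsilane (TMSCl), C[Si](C)(C)Cl
Why: Magnesium-halide-catalysed anti-aldol of an N-acyloxazolidinone (Evans-type soft enolisation, with silylation of the aldolate driving turnover); attack on the chelated Z-enolate anti to the auxiliary benzyl group through a boat transition state should set both centres as the (2R,3S)-anti adduct.

Step 6
Reactants: 8 (4S)-4-benzyl-3-[(2R,3S)-3-[4-(benzyloxy)-3-methoxyphenyl]-2-{5-bromo-3-methoxy-2-[(4-methoxybenzyl)oxy]phenyl}-3-(trimethylsilyloxy)propanoyl]-1,3-oxazolidin-2-one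
Product: 10 (1S,2S)-1-[4-(benzyloxy)-3-methoxyphenyl]-2-{5-bromo-3-methoxy-2-[(4-methoxybenzyl)oxy]phenyl}propane-1,3-diol, via O-trimethylsilyl alcohol 9 (not isolated)
Conditions: LiBH4, MeOH (2 equiv), THF, 0 °C; then K2CO3, MeOH, rt
Reagents that add atoms: none
Why: Reductive cleavage of the N-acyl oxazolidinone by LiBH4 (the silyl ether blocks retro-aldol, the auxiliary is recovered), followed by methanolysis of the TMS ether; neither stereocentre is touched.

Step 7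
Reactants: 10 (1S,2S)-1-[4-(benzyloxy)-3-methoxyphenyl]-2-{5-bromo-3-methoxy-2-[(4-methoxybenzyl)oxy]phenyl}propane-1,3-diol
Product: 11 (1S,2S)-1-[4-(benzyloxy)-3-methoxyphenyl]-2-{5-bromo-3-methoxy-2-[(4-methoxybenzyl)oxy]phenyl}-3-(triisopropylsilyloxy)propan-1-ol
Conditions: TIPSCl (1.1 equiv), imidazole, CH2Cl2/DMF, 0 °C to rt
Reagents that add atoms: chlorotriisopropylsilane (TIPSCl), CC(C)[Si](Cl)(C(C)C)C(C)C
Why: Selective silylation of the primary hydroxyl over the hindered secondary benzylic one; 11 is the common intermediate of both halves.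

Step 8
Reactants: 11 (1S,2S)-1-[4-(benzyloxy)-3-methoxyphenyl]-2-{5-bromo-3-methoxy-2-[(4-methoxybenzyl)oxy]phenyl}-3-(triisopropylsilyloxy)propan-1-ol
Product: 12 (2R,3S)-2-[4-(benzyloxy)-3-methoxyphenyl]-5-bromo-7-methoxy-3-[(triisopropylsilyloxy)methyl]-2,3-dihydro-1-benzofuran
Conditions: TFA (10 vol%), anisole (5 equiv), CH2Cl2, 0 °C; NaHCO3 quench
Reagents that add atoms: none
Why: TFA cleaves the aryl PMB ether (cation scavenged by anisole) and ionises the electron-rich benzylic alcohol, and the freed ring-C phenol captures the benzylic cation (SN1 cycloetherification to the five-membered ring); attack anti to the C-3 CH2OTIPS group and reversibility under acid should give the 2,3-trans (2R,3S) ring whatever the carbinol configuration.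

Step 9
Reactants: 13 dimethyl malonate; 14 (S)-2-(chloromethyl)oxirane ((S)-epichlorohydrin)
Product: 15 methyl (1R,5S)-2-oxo-3-oxabicyclo[3.1.0]hexane-1-carboxylate
Conditions: NaOMe (1 equiv), MeOH, 0 °C to reflux
Reagents that add atoms: none
Why: The malonate opens the epoxide at CH2, the alkoxide closes a new epoxide with loss of chloride, and the malonate anion closes the cyclopropane by 3-exo-tet attack with inversion before lactonisation, so the (5S) centre derives from (S)-epichlorohydrin.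

Step 10
Reactants: 12 (2R,3S)-2-[4-(benzyloxy)-3-methoxyphenyl]-5-bromo-7-methoxy-3-[(triisopropylsilyloxy)methyl]-2,3-dihydro-1-benzofuran; 15 methyl (1R,5S)-2-oxo-3-oxabicyclo[3.1.0]hexane-1-carboxylate
Product: 17 methyl (3R,4S)-4-({(2R,3S)-2-[4-(benzyloxy)-3-methoxyphenyl]-7-methoxy-3-[(triisopropylsilyloxy)methyl]-2,3-dihydro-1-benzofuran-5-yl}methyl)-2-oxooxolane-3-carboxylate, via arylmagnesium bromide 16 (not isolated)
Conditions: Mg turnings, LiCl, THF, 40 °C; then CuI (10 mol%), 15 (1.5 equiv), THF, −30 to 0 °C; aq NH4Cl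
Reagents that add atoms: none
Why: Copper-catalysed homoconjugate addition of the aryl Grignard reagent to the doubly activated cyclopropane (SN2 at the cyclopropane CH2 with the malonate-type enolate as leaving group); lactone C-4 is untouched and stays (S), and the epimerisable C-3 settles trans on protonation.

Step 11
Reactants: 17 methyl (3R,4S)-4-({(2R,3S)-2-[4-(benzyloxy)-3-methoxyphenyl]-7-methoxy-3-[(triisopropylsilyloxy)methyl]-2,3-dihydro-1-benzofuran-5-yl}methyl)-2-oxooxolane-3-carboxylate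
Product: 19 (4S)-4-({(2R,3S)-2-[4-(benzyloxy)-3-methoxyphenyl]-7-methoxy-3-[(triisopropylsilyloxy)methyl]-2,3-dihydro-1-benzofuran-5-yl}methyl)-3-methylideneoxolan-2-one, via carboxy lactone 18 (not isolated)
Conditions: LiOH, THF/H2O, 0 °C to rt; then AcOH to pH 4–5, Et2NH, 37% aq HCHO, NaOAc, 60 °C
Reagents that add atoms: formaldehyde, C=O
Why: Saponification and relactonisation give the malonic half-acid, which undergoes the classical decarboxylative Mannich methylenation (aminomethylation, loss of CO2 and amine) to the α-methylene lactone without touching C-4.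

Step 12
Reactants: 11 (1S,2S)-1-[4-(benzyloxy)-3-methoxyphenyl]-2-{5-bromo-3-methoxy-2-[(4-methoxybenzyl)oxy]phenyl}-3-(triisopropylsilyloxy)propan-1-ol
Product: 20 (1S,2S)-1-[4-(benzyloxy)-3-methoxyphenyl]-2-{3-methoxy-2-[(4-methoxybenzyl)oxy]-5-(4,4,5,5-tetramethyl-1,3,2-dioxaborolan-2-yl)phenyl}-3-(triisopropylsilyloxy)propan-1-ol
Conditions: B2pin2, Pd(dppf)Cl2 (5 mol%), KOAc, 1,4-dioxane, 85 °C
Reagents that add atoms: bis(pinacolato)diboron, CC1(C)OB(OC1(C)C)B1OC(C)(C)C(C)(C)O1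
Why: Miyaura borylation of the unhindered aryl bromide; the weak acetate base leaves the free secondary alcohol, the silyl ether and both benzylic-type aryl ethers alone.

Step 13
Reactants: 19 (4S)-4-({(2R,3S)-2-[4-(benzyloxy)-3-methoxyphenyl]-7-methoxy-3-[(triisopropylsilyloxy)methyl]-2,3-dihydro-1-benzofuran-5-yl}methyl)-3-methylideneoxolan-2-one; 20 (1S,2S)-1-[4-(benzyloxy)-3-methoxyphenyl]-2-{3-methoxy-2-[(4-methoxybenzyl)oxy]-5-(4,4,5,5-tetramethyl-1,3,2-dioxaborolan-2-yl)phenyl}-3-(triisopropylsilyloxy)propan-1-ol (1.3 equiv)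
Product: 22 (3S,4S)-3-{3-[(1S,2S)-1-[4-(benzyloxy)-3-methoxyphenyl]-1-hydroxy-3-(triisopropylsilyloxy)propan-2-yl]-5-methoxy-4-[(4-methoxybenzyl)oxy]benzyl}-4-({(2R,3S)-2-[4-(benzyloxy)-3-methoxyphenyl]-7-methoxy-3-[(triisopropylsilyloxy)methyl]-2,3-dihydro-1-benzofuran-5-yl}methyl)oxolan-2-one, via cis-lactone epimer 21 (not isolated)
Conditions: [Rh(OH)(cod)]2 (3 mol%), K3PO4 (0.5 equiv), 1,4-dioxane/H2O (10:1), 50 °C; solvent exchange; then DBU, toluene, 60 °C
Reagents that add atoms: none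
Why: Transmetalation of boronate 20 to the hydroxo complex of monovalent rhodium gives an aryl–rhodium species that inserts the exocyclic C=C of 19 with the aryl group going to the unsubstituted CH2 terminus (1,4-addition), and water protonates the resulting oxa-π-allyl rhodium enolate and regenerates Rh–OH. The closest known reaction type is the Hayashi–Miyaura 1,4-addition of arylboron reagents to α-methylene carbonyl compounds with in situ protonation. No ring is closed. The one new stereocentre, lactone C-3, is governed by the existing C-4 centre: kinetic protonation anti to the C-4 benzyl group should favour the cis epimer 21, and DBU then equilibrates C-3 (the only acidic centre) to the more stable trans (3S,4S) lactone 22. The step needs 1,4-arylation to outrun protodeboronation, Heck-type β-hydride elimination and oxa-Michael addition; the aqueous medium (fast enolate protonolysis), the unhindered boron-bearing carbon flanked by two C–H positions, the mild base and the protected phenols and primary alcohols should secure this.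

Step 14
Reactants: 22 (3S,4S)-3-{3-[(1S,2S)-1-[4-(benzyloxy)-3-methoxyphenyl]-1-hydroxy-3-(triisopropylsilyloxy)propan-2-yl]-5-methoxy-4-[(4-methoxybenzyl)oxy]benzyl}-4-({(2R,3S)-2-[4-(benzyloxy)-3-methoxyphenyl]-7-methoxy-3-[(triisopropylsilyloxy)methyl]-2,3-dihydro-1-benzofuran-5-yl}methyl)oxolan-2-one
Product: 23 (3S,4S)-3-{3-[(1S,2S)-1-[4-(benzyloxy)-3-methoxyphenyl]-1,3-dihydroxypropan-2-yl]-5-methoxy-4-[(4-methoxybenzyl)oxy]benzyl}-4-({(2R,3S)-2-[4-(benzyloxy)-3-methoxyphenyl]-3-(hydroxymethyl)-7-methoxy-2,3-dihydro-1-benzofuran-5-yl}methyl)oxolan-2-one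
Conditions: TBAF (3 equiv), AcOH (3 equiv), THF, 0 °C to rt
Reagents that add atoms: none
Why: Buffered fluoride removes both primary TIPS ethers while the phenols are still protected, so no quinone methide can form and the lactone is not opened.

Step 15
Reactants: 23 (3S,4S)-3-{3-[(1S,2S)-1-[4-(benzyloxy)-3-methoxyphenyl]-1,3-dihydroxypropan-2-yl]-5-methoxy-4-[(4-methoxybenzyl)oxy]benzyl}-4-({(2R,3S)-2-[4-(benzyloxy)-3-methoxyphenyl]-3-(hydroxymethyl)-7-methoxy-2,3-dihydro-1-benzofuran-5-yl}methyl)oxolan-2-one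
Product: 24 (3S,4S)-3-{3-[(1S,2S)-1,3-dihydroxy-1-(4-hydroxy-3-methoxyphenyl)propan-2-yl]-4-hydroxy-5-methoxybenzyl}-4-{[(2R,3S)-2-(4-hydroxy-3-methoxyphenyl)-3-(hydroxymethyl)-7-methoxy-2,3-dihydro-1-benzofuran-5-yl]methyl}oxolan-2-one (CNP0186558.3)
Conditions: H2 (1 atm), 10% Pd/C, EtOAc/EtOH (1:1), rt, stopped at full conversion
Reagents that add atoms: none
Why: Neutral hydrogenolysis cleaves the two aryl benzyl ethers and the aryl PMB ether; acid is avoided because the free ring-B phenol would otherwise close onto the benzylic alcohol, and short reaction at 1 atm should spare the benzylic C–O bonds.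

Compound list
1 | 5-bromo-2-hydroxy-3-methoxybenzaldehyde | O=Cc1cc(Br)cc(OC)c1O | starting material
2 | 5-bromo-3-methoxy-2-[(4-methoxybenzyl)oxy]benzaldehyde | O=Cc1cc(Br)cc(OC)c1OCc1ccc(OC)cc1 | intermediate
3 | {5-bromo-3-methoxy-2-[(4-methoxybenzyl)oxy]phenyl}acetonitrile | N#CCc1cc(Br)cc(OC)c1OCc1ccc(OC)cc1 | intermediate
4 | {5-bromo-3-methoxy-2-[(4-methoxybenzyl)oxy]phenyl}acetic acid | OC(=O)Cc1cc(Br)cc(OC)c1OCc1ccc(OC)cc1 | intermediate
5 | (S)-4-benzyl-1,3-oxazolidin-2-one | O=C1N[C@@H](Cc2ccccc2)CO1 | starting material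
6 | (S)-4-benzyl-3-({5-bromo-3-methoxy-2-[(4-methoxybenzyl)oxy]phenyl}acetyl)-1,3-oxazolidin-2-one | O=C(Cc1cc(Br)cc(OC)c1OCc1ccc(OC)cc1)N1[C@@H](Cc2ccccc2)COC1=O | intermediate
7 | 4-(benzyloxy)-3-methoxybenzaldehyde | O=Cc1ccc(OCc2ccccc2)c(OC)c1 | starting material
8 | (4S)-4-benzyl-3-[(2R,3S)-3-[4-(benzyloxy)-3-methoxyphenyl]-2-{5-bromo-3-methoxy-2-[(4-methoxybenzyl)oxy]phenyl}-3-(trimethylsilyloxy)propanoyl]-1,3-oxazolidin-2-one | O=C([C@H](c1cc(Br)cc(OC)c1OCc1ccc(OC)cc1)[C@H](O[Si](C)(C)C)c1ccc(OCc2ccccc2)c(OC)c1)N1[C@@H](Cc2ccccc2)COC1=O | intermediate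
9 | (2S,3S)-3-[4-(benzyloxy)-3-methoxyphenyl]-2-{5-bromo-3-methoxy-2-[(4-methoxybenzyl)oxy]phenyl}-3-(trimethylsilyloxy)propan-1-ol | OC[C@H](c1cc(Br)cc(OC)c1OCc1ccc(OC)cc1)[C@H](O[Si](C)(C)C)c1ccc(OCc2ccccc2)c(OC)c1 | intermediate
10 | (1S,2S)-1-[4-(benzyloxy)-3-methoxyphenyl]-2-{5-bromo-3-methoxy-2-[(4-methoxybenzyl)oxy]phenyl}propane-1,3-diol | OC[C@H](c1cc(Br)cc(OC)c1OCc1ccc(OC)cc1)[C@H](O)c1ccc(OCc2ccccc2)c(OC)c1 | intermediate
11 | (1S,2S)-1-[4-(benzyloxy)-3-methoxyphenyl]-2-{5-bromo-3-methoxy-2-[(4-methoxybenzyl)oxy]phenyl}-3-(triisopropylsilyloxy)propan-1-ol | CC(C)[Si](OC[C@H](c1cc(Br)cc(OC)c1OCc1ccc(OC)cc1)[C@H](O)c1ccc(OCc2ccccc2)c(OC)c1)(C(C)C)C(C)C | intermediate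
12 | (2R,3S)-2-[4-(benzyloxy)-3-methoxyphenyl]-5-bromo-7-methoxy-3-[(triisopropylsilyloxy)methyl]-2,3-dihydro-1-benzofuran | Brc1cc(OC)c2c(c1)[C@@H](CO[Si](C(C)C)(C(C)C)C(C)C)[C@H](c1ccc(OCc3ccccc3)c(OC)c1)O2 | intermediate
13 | dimethyl malonate | COC(=O)CC(=O)OC | starting material
14 | (S)-2-(chloromethyl)oxirane | ClC[C@@H]1CO1 | starting material
15 | methyl (1R,5S)-2-oxo-3-oxabicyclo[3.1.0]hexane-1-carboxylate | COC(=O)[C@@]12C[C@@H]1COC2=O | intermediate
16 | {(2R,3S)-2-[4-(benzyloxy)-3-methoxyphenyl]-7-methoxy-3-[(triisopropylsilyloxy)methyl]-2,3-dihydro-1-benzofuran-5-yl}magnesium bromide | Br[Mg]c1cc(OC)c2c(c1)[C@@H](CO[Si](C(C)C)(C(C)C)C(C)C)[C@H](c1ccc(OCc3ccccc3)c(OC)c1)O2 | intermediate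
17 | methyl (3R,4S)-4-({(2R,3S)-2-[4-(benzyloxy)-3-methoxyphenyl]-7-methoxy-3-[(triisopropylsilyloxy)methyl]-2,3-dihydro-1-benzofuran-5-yl}methyl)-2-oxooxolane-3-carboxylate | COC(=O)[C@@H]1C(=O)OC[C@H]1Cc1cc(OC)c2c(c1)[C@@H](CO[Si](C(C)C)(C(C)C)C(C)C)[C@H](c1ccc(OCc3ccccc3)c(OC)c1)O2 | intermediate
18 | (3R,4S)-4-({(2R,3S)-2-[4-(benzyloxy)-3-methoxyphenyl]-7-methoxy-3-[(triisopropylsilyloxy)methyl]-2,3-dihydro-1-benzofuran-5-yl}methyl)-2-oxooxolane-3-carboxylic acid | OC(=O)[C@@H]1C(=O)OC[C@H]1Cc1cc(OC)c2c(c1)[C@@H](CO[Si](C(C)C)(C(C)C)C(C)C)[C@H](c1ccc(OCc3ccccc3)c(OC)c1)O2 | intermediate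
19 | (4S)-4-({(2R,3S)-2-[4-(benzyloxy)-3-methoxyphenyl]-7-methoxy-3-[(triisopropylsilyloxy)methyl]-2,3-dihydro-1-benzofuran-5-yl}methyl)-3-methylideneoxolan-2-one | C=C1C(=O)OC[C@H]1Cc1cc(OC)c2c(c1)[C@@H](CO[Si](C(C)C)(C(C)C)C(C)C)[C@H](c1ccc(OCc3ccccc3)c(OC)c1)O2 | intermediate
20 | (1S,2S)-1-[4-(benzyloxy)-3-methoxyphenyl]-2-{3-methoxy-2-[(4-methoxybenzyl)oxy]-5-(4,4,5,5-tetramethyl-1,3,2-dioxaborolan-2-yl)phenyl}-3-(triisopropylsilyloxy)propan-1-ol | CC(C)[Si](OC[C@H](c1cc(B2OC(C)(C)C(C)(C)O2)cc(OC)c1OCc1ccc(OC)cc1)[C@H](O)c1ccc(OCc2ccccc2)c(OC)c1)(C(C)C)C(C)C | intermediate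
21 | (3R,4S)-cis epimer of 22 (same substituents, lactone C-3 inverted) | COc1cc([C@@H](O)[C@H](CO[Si](C(C)C)(C(C)C)C(C)C)c2cc(C[C@H]3C(=O)OC[C@H]3Cc3cc(OC)c4c(c3)[C@@H](CO[Si](C(C)C)(C(C)C)C(C)C)[C@H](c3ccc(OCc5ccccc5)c(OC)c3)O4)cc(OC)c2OCc2ccc(OC)cc2)ccc1OCc1ccccc1 | intermediate
22 | (3S,4S)-3-{3-[(1S,2S)-1-[4-(benzyloxy)-3-methoxyphenyl]-1-hydroxy-3-(triisopropylsilyloxy)propan-2-yl]-5-methoxy-4-[(4-methoxybenzyl)oxy]benzyl}-4-({(2R,3S)-2-[4-(benzyloxy)-3-methoxyphenyl]-7-methoxy-3-[(triisopropylsilyloxy)methyl]-2,3-dihydro-1-benzofuran-5-yl}methyl)oxolan-2-one | COc1cc([C@@H](O)[C@H](CO[Si](C(C)C)(C(C)C)C(C)C)c2cc(C[C@@H]3C(=O)OC[C@H]3Cc3cc(OC)c4c(c3)[C@@H](CO[Si](C(C)C)(C(C)C)C(C)C)[C@H](c3ccc(OCc5ccccc5)c(OC)c3)O4)cc(OC)c2OCc2ccc(OC)cc2)ccc1OCc1ccccc1 | intermediate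
23 | (3S,4S)-3-{3-[(1S,2S)-1-[4-(benzyloxy)-3-methoxyphenyl]-1,3-dihydroxypropan-2-yl]-5-methoxy-4-[(4-methoxybenzyl)oxy]benzyl}-4-({(2R,3S)-2-[4-(benzyloxy)-3-methoxyphenyl]-3-(hydroxymethyl)-7-methoxy-2,3-dihydro-1-benzofuran-5-yl}methyl)oxolan-2-one | COc1cc([C@@H](O)[C@H](CO)c2cc(C[C@@H]3C(=O)OC[C@H]3Cc3cc(OC)c4c(c3)[C@@H](CO)[C@H](c3ccc(OCc5ccccc5)c(OC)c3)O4)cc(OC)c2OCc2ccc(OC)cc2)ccc1OCc1ccccc1 | intermediate
24 | (3S,4S)-3-{3-[(1S,2S)-1,3-dihydroxy-1-(4-hydroxy-3-methoxyphenyl)propan-2-yl]-4-hydroxy-5-methoxybenzyl}-4-{[(2R,3S)-2-(4-hydroxy-3-methoxyphenyl)-3-(hydroxymethyl)-7-methoxy-2,3-dihydro-1-benzofuran-5-yl]methyl}oxolan-2-one | COc1cc([C@@H](O)[C@H](CO)c2cc(C[C@@H]3C(=O)OC[C@H]3Cc3cc(OC)c4c(c3)[C@@H](CO)[C@H](c3ccc(O)c(OC)c3)O4)cc(OC)c2O)ccc1O | target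

Total step count: 15. Longest linear sequence: 13 steps (steps 1–8, 10, 11, 13, 14, 15).

Steps most likely to fail

Step 13 (key step). Protodeboronation of the electron-rich boronate may outrun insertion into the 1,1-disubstituted acceptor, the lactone may be opened by the aqueous base, and equilibration may stop short of the trans lactone. The fallback reverses the polarity (Negishi coupling); it sets out from 17 and bromide 11 and comes back at 22. Saponification of 17 with LiOH and acidification gives acid 18. BH3·SMe2 then reduces the carboxylic acid chemoselectively to (3R,4S)-3-(hydroxymethyl)-4-(dihydrobenzofuranylmethyl)oxolan-2-one F1, which locks the trans relationship. Iodination (I2, PPh3, imidazole) gives the iodomethyl lactone F2, and zinc dust in DMF converts it into the alkylzinc iodide F3, a zinc homoenolate that holds its C-3 configuration. Coupling of F3 (in excess, to allow for the free hydroxyl of 11) with 11 under Pd2(dba)3/SPhos in DMF at 40 °C gives 22 directly.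

Step 5. Enolisation of the hindered ortho-alkoxy arylacetyl imide and addition to an electron-rich aldehyde may be slow or reversible, and the anti/syn selectivity may be poor. The fallback is a boron-mediated syn-aldol with the enantiomeric auxiliary followed by inversion of the carbinol; it sets out from 4 and comes back at 11. Acid 4 is attached to (R)-4-benzyl-1,3-oxazolidin-2-one to give the imide F4. Bu2BOTf, i-Pr2NEt and aldehyde 7 (CH2Cl2, −78 to 0 °C) give the (2R,3R)-syn adduct F5, and LiBH4 reduces it to the (1R,2S)-diol F6. TIPSCl/imidazole gives the primary silyl ether F7. Mitsunobu reaction (4-nitrobenzoic acid, PPh3, DIAD) inverts the benzylic carbinol to the (1S,2S)-4-nitrobenzoate F8, and K2CO3/MeOH releases 11. F7 can also enter step 8 unchanged, because that ring closure is stereoconvergent.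

Step 10. Formation of the functionalised aryl Grignard reagent may be sluggish, and 1,2-addition to the lactone or ester carbonyl may compete with opening of the cyclopropane. The fallback builds the same lactone by a Heck reaction and organocatalytic alkylation; it sets out from 12 and comes back at 17. Jeffery–Heck reaction of 12 with allyl alcohol (Pd(OAc)2, Bu4NCl, NaHCO3, DMF, 80 °C) gives the 3-arylpropanal F9. Photoredox organocatalytic α-alkylation with dimethyl bromomalonate (Ru(bpy)3Cl2, visible light, 2,6-lutidine, and the enantiomer of 2-tert-butyl-3,5-dimethylimidazolidin-4-one triflate salt that delivers the (S)-aldehyde) gives the alkylated aldehyde F10. NaBH4 in MeOH reduces it to the hydroxy diester F11, which lactonises to 17.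

Further compounds
F1 | step 13 | (3R,4S)-3-(hydroxymethyl)-4-({(2R,3S)-2-[4-(benzyloxy)-3-methoxyphenyl]-7-methoxy-3-[(triisopropylsilyloxy)methyl]-2,3-dihydro-1-benzofuran-5-yl}methyl)oxolan-2-one | OC[C@@H]1C(=O)OC[C@H]1Cc1cc(OC)c2c(c1)[C@@H](CO[Si](C(C)C)(C(C)C)C(C)C)[C@H](c1ccc(OCc3ccccc3)c(OC)c1)O2
F2 | step 13 | (3S,4S)-3-(iodomethyl)-4-({(2R,3S)-2-[4-(benzyloxy)-3-methoxyphenyl]-7-methoxy-3-[(triisopropylsilyloxy)methyl]-2,3-dihydro-1-benzofuran-5-yl}methyl)oxolan-2-one | IC[C@@H]1C(=O)OC[C@H]1Cc1cc(OC)c2c(c1)[C@@H](CO[Si](C(C)C)(C(C)C)C(C)C)[C@H](c1ccc(OCc3ccccc3)c(OC)c1)O2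
F3 | step 13 | {[(3S,4S)-4-({(2R,3S)-2-[4-(benzyloxy)-3-methoxyphenyl]-7-methoxy-3-[(triisopropylsilyloxy)methyl]-2,3-dihydro-1-benzofuran-5-yl}methyl)-2-oxooxolan-3-yl]methyl}zinc iodide | I[Zn]C[C@@H]1C(=O)OC[C@H]1Cc1cc(OC)c2c(c1)[C@@H](CO[Si](C(C)C)(C(C)C)C(C)C)[C@H](c1ccc(OCc3ccccc3)c(OC)c1)O2
F4 | step 5 | (R)-4-benzyl-3-({5-bromo-3-methoxy-2-[(4-methoxybenzyl)oxy]phenyl}acetyl)-1,3-oxazolidin-2-one | O=C(Cc1cc(Br)cc(OC)c1OCc1ccc(OC)cc1)N1[C@H](Cc2ccccc2)COC1=O
F5 | step 5 | (4R)-4-benzyl-3-[(2R,3R)-3-[4-(benzyloxy)-3-methoxyphenyl]-2-{5-bromo-3-methoxy-2-[(4-methoxybenzyl)oxy]phenyl}-3-hydroxypropanoyl]-1,3-oxazolidin-2-one | O=C([C@H](c1cc(Br)cc(OC)c1OCc1ccc(OC)cc1)[C@@H](O)c1ccc(OCc2ccccc2)c(OC)c1)N1[C@H](Cc2ccccc2)COC1=O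
F6 | step 5 | (1R,2S)-1-[4-(benzyloxy)-3-methoxyphenyl]-2-{5-bromo-3-methoxy-2-[(4-methoxybenzyl)oxy]phenyl}propane-1,3-diol | OC[C@H](c1cc(Br)cc(OC)c1OCc1ccc(OC)cc1)[C@@H](O)c1ccc(OCc2ccccc2)c(OC)c1
F7 | step 5 | (1R,2S)-1-[4-(benzyloxy)-3-methoxyphenyl]-2-{5-bromo-3-methoxy-2-[(4-methoxybenzyl)oxy]phenyl}-3-(triisopropylsilyloxy)propan-1-ol | CC(C)[Si](OC[C@H](c1cc(Br)cc(OC)c1OCc1ccc(OC)cc1)[C@@H](O)c1ccc(OCc2ccccc2)c(OC)c1)(C(C)C)C(C)C
F8 | step 5 | (1S,2S)-1-[4-(benzyloxy)-3-methoxyphenyl]-2-{5-bromo-3-methoxy-2-[(4-methoxybenzyl)oxy]phenyl}-3-(triisopropylsilyloxy)propyl 4-nitrobenzoate | CC(C)[Si](OC[C@H](c1cc(Br)cc(OC)c1OCc1ccc(OC)cc1)[C@H](OC(=O)c1ccc(cc1)[N+]([O-])=O)c1ccc(OCc2ccccc2)c(OC)c1)(C(C)C)C(C)C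
F9 | step 10 | 3-{(2R,3S)-2-[4-(benzyloxy)-3-methoxyphenyl]-7-methoxy-3-[(triisopropylsilyloxy)methyl]-2,3-dihydro-1-benzofuran-5-yl}propanal | O=CCCc1cc(OC)c2c(c1)[C@@H](CO[Si](C(C)C)(C(C)C)C(C)C)[C@H](c1ccc(OCc3ccccc3)c(OC)c1)O2
F10 | step 10 | dimethyl 2-[(2S)-1-oxo-3-{(2R,3S)-2-[4-(benzyloxy)-3-methoxyphenyl]-7-methoxy-3-[(triisopropylsilyloxy)methyl]-2,3-dihydro-1-benzofuran-5-yl}propan-2-yl]propanedioate | O=C[C@H](C(C(=O)OC)C(=O)OC)Cc1cc(OC)c2c(c1)[C@@H](CO[Si](C(C)C)(C(C)C)C(C)C)[C@H](c1ccc(OCc3ccccc3)c(OC)c1)O2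
F11 | step 10 | dimethyl 2-[(2S)-1-hydroxy-3-{(2R,3S)-2-[4-(benzyloxy)-3-methoxyphenyl]-7-methoxy-3-[(triisopropylsilyloxy)methyl]-2,3-dihydro-1-benzofuran-5-yl}propan-2-yl]propanedioate | OC[C@H](C(C(=O)OC)C(=O)OC)Cc1cc(OC)c2c(c1)[C@@H](CO[Si](C(C)C)(C(C)C)C(C)C)[C@H](c1ccc(OCc3ccccc3)c(OC)c1)O2
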